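A direct plan would build the quaternary carbon C12 first, by Claisen rearrangement of a chiral-pool allylic alcohol, and carry it through an aldol condensation with an ethyl-substituted benzaldehyde and a Friedel–Crafts cyclialkylation to the tricyclic alkylidene lactone A1. It would then add a nitromethyl group to C7 (A2) and finish with an intramolecular aldol condensation of keto aldehyde A3 that closes the cycloheptenone.
Its weakest steps would be:
- The run-up to A1: about a dozen linear steps of protection, reduction, olefination and ester differentiation for a tetralin with one stereocentre.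
- The passage from A2 to A3: the lactone would be opened to an amide, the alcohol oxidised and masked as a dithiane, a Nef reaction and an acyl-anion addition run, and the aldehyde unmasked; some six steps of protection and redox change would add two carbons.
- The last aldol closure: C8 would enter as an epimeric mixture and be corrected only by enolisation of an α-acyloxy ketone while a bridged seven-membered ring forms next to a free aldehyde.

**Retrosynthetic overview**
The γ-lactone (C7–C8–O9–C10–C11) is read as a ring-expanded cyclobutanone, and its C7–C11 bond, shared with the tetralin and the cycloheptenone, as a former styrene double bond.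
Key cut: C7–C8 and C10–C11 are formed together by an intramolecular [2+2] cycloaddition of a (Z)-vinylketene onto the C7=C11 bond of a 1,2-dihydronaphthalene; the tether C15=C14–C13 becomes the seven-membered ring.
Ring order: tetralin (one-pot Friedel–Crafts annulation of ethylbenzene), then cycloheptene and cyclobutanone at once, then lactone by Baeyer–Villiger oxygen insertion, then enone by singlet-oxygen transposition, with arene bromination last.
C12 is set once, by CBS reduction and suprafacial Eschenmoser–Claisen chirality transfer; C7, C8 and C11 follow from C12 in the key step, so no epimer needs correcting and no protecting group is used (11 steps).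

Key step: step 8

Assumptions: atom labels follow the salimabromide skeleton (C7 benzylic CH, C8 CH–O, O9, C10 lactone C=O, C11 CH, C12 C–CH3, C13/C14/C15 the three remaining carbons of the seven-membered ring, C16 CMe2). In the CBS reduction the fused arene is taken as the larger flank of the ketone, as in 1-tetralone; if the sense proved opposite, the (S)-catalyst would be used.

Step 1
Reactants: 1 ethylbenzene; 2 5,5-dimethyloxolan-2-one
Product: 4 7-ethyl-4,4-dimethyl-3,4-dihydronaphthalen-1(2H)-one, via 4-(4-ethylphenyl)-4-methylpentanoic acid 3 (not isolated)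
Conditions: AlCl3 (3 equiv), ethylbenzene (8 equiv, solvent), 0 °C → 70 °C; ice/HCl
Reagents that add atoms: none
Why: One-pot Friedel–Crafts alkylation–acylation (lactone/AlCl3 tetralone annulation): the tertiary cation alkylates para to ethyl and the tethered acyl group can then close only ortho to the new quaternary carbon, so ethyl ends at C7 of the tetralone without a regiochemical choice.

Step 2
Reactants: 4 7-ethyl-4,4-dimethyl-3,4-dihydronaphthalen-1(2H)-one
Product: 6 7-ethyl-4,4-dimethylnaphthalen-1(4H)-one, via α-phenylselanyl ketone 5 (not isolated)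
Conditions: LiN(i-Pr)2 (1.1 equiv), THF, −78 °C; PhSeCl (1.15 equiv); then 30% H2O2, pyridine, CH2Cl2, 0 °C → rt
Reagents that add atoms: none
Why: α-Selenenylation of the ketone enolate and selenoxide syn-elimination should give the enone, which cannot tautomerise to a naphthol because C4 is quaternary.

Step 3
Reactants: 6 7-ethyl-4,4-dimethylnaphthalen-1(4H)-one
Product: 8 7-ethyl-3,4,4-trimethylnaphthalen-1(4H)-one, via silyl enol ether 7 (not isolated)
Conditions: Me2CuLi (1.5 equiv, from CuI and MeLi), Me3SiCl (3 equiv), THF, −78 → −20 °C; filtration, solvent change; then Pd(OAc)2 (1.1 equiv), MeCN, rt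
Reagents that add atoms: lithium dimethylcuprate, [Li+].C[Cu-]C
Why: Chlorosilane-accelerated cuprate 1,4-addition places the methyl group next to the gem-dimethyl carbon and Saegusa–Ito dehydrosilylation of the trapped silyl enol ether restores the enone, which erases the transient C3 stereocentre.

Step 4
Reactants: 8 7-ethyl-3,4,4-trimethylnaphthalen-1(4H)-one
Product: 9 (1S)-7-ethyl-3,4,4-trimethyl-1,4-dihydronaphthalen-1-ol
Conditions: (R)-1-methyl-3,3-diphenyltetrahydro-1H,3H-pyrrolo[1,2-c][1,3,2]oxazaborole (0.2 equiv), catecholborane (1.5 equiv), toluene, −78 °C; pH 7 buffer; Et3N-deactivated silica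
Reagents that add atoms: none
Why: Corey–Bakshi–Shibata reduction: the ketone should bind to the catalyst boron anti to the fused arene and take hydride on one face, which sets the (S)-carbinol, the only stereocentre of the route that a reagent controls.

Step 5
Reactants: 9 (1S)-7-ethyl-3,4,4-trimethyl-1,4-dihydronaphthalen-1-ol; 10 1,1-dimethoxy-N,N-dimethylethan-1-amine
Product: 12 2-[(2R)-6-ethyl-1,1,2-trimethyl-1,2-dihydronaphthalen-2-yl]-N,N-dimethylacetamide, via ketene N,O-acetal 11 (not isolated)
Conditions: 10 (5 equiv), xylenes, 130 °C, MeOH distilled off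
Reagents that add atoms: none
Why: Eschenmoser–Claisen rearrangement under acid-free conditions that the doubly activated alcohol tolerates: the [3,3] shift is suprafacial across the ring, so the new C–C bond forms on the face from which the C–O bond leaves, which transfers the (S)-carbinol chirality to quaternary C12 (R) and moves the alkene to C7=C11.

Step 6
Reactants: 12 2-[(2R)-6-ethyl-1,1,2-trimethyl-1,2-dihydronaphthalen-2-yl]-N,N-dimethylacetamide
Product: 13 2-[(2R)-6-ethyl-1,1,2-trimethyl-1,2-dihydronaphthalen-2-yl]acetaldehyde
Conditions: Cp2Zr(H)Cl (1.6 equiv), THF, rt, 20 min; silica gel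
Reagents that add atoms: none
Why: Schwartz-reagent reduction of the tertiary amide stops at the aldehyde through a zirconated hemiaminal and should be faster than hydrozirconation of the hindered cyclic styrene.

Step 7
Reactants: 13 2-[(2R)-6-ethyl-1,1,2-trimethyl-1,2-dihydronaphthalen-2-yl]acetaldehyde; 14 (2-carboxyethyl)triphenylphosphonium bromide
Product: 16 (3Z)-5-[(2R)-6-ethyl-1,1,2-trimethyl-1,2-dihydronaphthalen-2-yl]pent-3-enoic acid, via carboxylate ylide 15 (not isolated)
Conditions: 14 (1.6 equiv), NaN(SiMe3)2 (3.2 equiv), THF, −78 °C; then 13, −78 °C → rt; 1 M HCl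
Reagents that add atoms: none
Why: Salt-free Wittig olefination with the non-stabilised carboxylate ylide should give the (Z)-β,γ-unsaturated acid, adding C15, C8 and C10 in one step with the cis geometry that the seven-membered ring needs.

Step 8
Reactants: 16 (3Z)-5-[(2R)-6-ethyl-1,1,2-trimethyl-1,2-dihydronaphthalen-2-yl]pent-3-enoic acid
Product: 19 bridged vinylcyclobutanone (7S,8R,11R,12R; four-membered ring C7–C8–C10(=O)–C11 across the former styrene bond; C8 joined to C12 by cis-C15H=C14H–C13H2), via acid chloride 17 (not isolated), via vinylketene 18 (not isolated)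
Conditions: (COCl)2 (1.5 equiv), DMF (cat.), CH2Cl2, 0 °C → rt, evaporate; then slow addition (6 h) to Et3N (5 equiv) in toluene, 110 °C, final 0.005 M
Reagents that add atoms: none
Why: Triethylamine removes the doubly activated α-hydrogen of acid chloride 17 to give the (Z)-vinylketene 18, whose ketene C=C adds to the C7=C11 styrene bond in a thermal, asynchronous [2+2] cycloaddition: the electrophilic ketene carbon C10 bonds to C11 while positive charge builds at benzylic C7, which C8 then captures. The closest known reactions are the intramolecular vinylketene–alkene cycloadditions that give bridged bicyclo[3.1.1]heptenones (chrysanthenone-type closures) and the keteniminium variants used for bridged cyclobutanones. Two rings close at once, the cyclobutanone (C7–C8–C10–C11) and the cycloheptene (C7–C8–C15=C14–C13–C12–C11), in the crossed (bridged, bicyclo[4.1.1]) mode in which the ketene α-carbon bonds to the distal alkene carbon. C7, C8 and C11 are all controlled by C12: the four-atom tether lets the ketene reach only the alkene face that carries C13 and addition to the cyclic cis-alkene is suprafacial, so only the all-cis adduct (7S,8R,11R) can form. The step needs the crossed and not the fused regiochemistry, which the styrene polarisation secures (a fused adduct would put positive charge on non-benzylic C11), and it needs the ketene C=C and not the vinyl group to react, which is the normal behaviour of vinylketenes towards unactivated alkenes. High dilution should suppress ketene dimerisation.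

Step 9
Reactants: 19 bridged vinylcyclobutanone
Product: 20 allylic γ-lactone (7S,8R,11R,12R; O9 between C8 and C10; alkene C14=C15)
Conditions: 30% H2O2 (3 equiv), AcOH/H2O (9:1), 0 → 5 °C
Reagents that add atoms: hydrogen peroxide, OO
Why: Baeyer–Villiger oxidation of the strained cyclobutanone should insert O9 between C10 and C8 with retention at C8, because of the two secondary α-carbons the allylic C8 (its C8–C10 bond overlaps with the C14=C15 π bond) migrates better than neopentylic C11, while H2O2 in acetic acid leaves the isolated alkene untouched.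

Step 10
Reactants: 20 allylic γ-lactone
Product: 22 didebromosalimabromide (7S,8S,11R,12R), via allylic hydroperoxide 21 (not isolated)
Conditions: O2, 5,10,15,20-tetraphenylporphyrin (1 mol %), CH2Cl2, white LED, 0 °C; then Ac2O (3 equiv), pyridine (5 equiv), 4-(dimethylamino)pyridine (cat.), 0 °C → rt
Reagents that add atoms: oxygen, O=O
Why: Schenck ene reaction of singlet oxygen followed by Kornblum–DeLaMare dehydration: the only allylic hydrogens that can be abstracted without making a bridgehead alkene are those on C13, so oxygen is forced onto C15 and the alkene moves to C13=C14, and the new C15 centre is lost when the hydroperoxide is dehydrated to the enone.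

Step 11
Reactants: 22 didebromosalimabromide
Product: 23 salimabromide
Conditions: Br2 (2.3 equiv), AgO2CCF3 (2.3 equiv), CF3CO2H, 0 °C → rt, dark
Reagents that add atoms: bromine, BrBr
Why: Electrophilic aromatic bromination with silver-activated bromine should go to the two positions ortho to ethyl, each doubly alkyl-activated, while the third free position is singly activated and shielded by the gem-dimethyl group and the electron-poor enone and the lactone react far more slowly than the trialkylbenzene.

**Compound list**

1 | ethylbenzene | CCc1ccccc1 | starting material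
2 | 5,5-dimethyloxolan-2-one | CC1(C)CCC(=O)O1 | starting material
3 | 4-(4-ethylphenyl)-4-methylpentanoic acid | CCc1ccc(cc1)C(C)(C)CCC(=O)O | intermediate (not isolated)
4 | 7-ethyl-4,4-dimethyl-3,4-dihydronaphthalen-1(2H)-one | CCc1ccc2c(c1)C(=O)CCC2(C)C | intermediate
5 | 7-ethyl-4,4-dimethyl-2-(phenylselanyl)-3,4-dihydronaphthalen-1(2H)-one | CCc1ccc2c(c1)C(=O)C([Se]c1ccccc1)CC2(C)C | intermediate (not isolated)
6 | 7-ethyl-4,4-dimethylnaphthalen-1(4H)-one | CCc1ccc2c(c1)C(=O)C=CC2(C)C | intermediate
7 | [(7-ethyl-3,4,4-trimethyl-3,4-dihydronaphthalen-1-yl)oxy]trimethylsilane (racemic at C3) | CCc1ccc2c(c1)C(O[Si](C)(C)C)=CC(C)C2(C)C | intermediate (not isolated)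
8 | 7-ethyl-3,4,4-trimethylnaphthalen-1(4H)-one | CCc1ccc2c(c1)C(=O)C=C(C)C2(C)C | intermediate
9 | (1S)-7-ethyl-3,4,4-trimethyl-1,4-dihydronaphthalen-1-ol | CCc1ccc2c(c1)[C@@H](O)C=C(C)C2(C)C | intermediate
10 | 1,1-dimethoxy-N,N-dimethylethan-1-amine | CC(OC)(OC)N(C)C | starting material
11 | 1-{[(1S)-7-ethyl-3,4,4-trimethyl-1,4-dihydronaphthalen-1-yl]oxy}-N,N-dimethylethen-1-amine | C=C(N(C)C)O[C@H]1C=C(C)C(C)(C)c2ccc(CC)cc21 | intermediate (not isolated)
12 | 2-[(2R)-6-ethyl-1,1,2-trimethyl-1,2-dihydronaphthalen-2-yl]-N,N-dimethylacetamide | CN(C)C(=O)C[C@]1(C)C=Cc2cc(CC)ccc2C1(C)C | intermediate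
13 | 2-[(2R)-6-ethyl-1,1,2-trimethyl-1,2-dihydronaphthalen-2-yl]acetaldehyde | O=CC[C@]1(C)C=Cc2cc(CC)ccc2C1(C)C | intermediate
14 | (2-carboxyethyl)triphenylphosphonium bromide | OC(=O)CC[P+](c1ccccc1)(c1ccccc1)c1ccccc1.[Br-] | starting material
15 | sodium 3-(triphenyl-λ5-phosphanylidene)propanoate | [Na+].[O-]C(=O)CC=P(c1ccccc1)(c1ccccc1)c1ccccc1 | intermediate (not isolated)
16 | (3Z)-5-[(2R)-6-ethyl-1,1,2-trimethyl-1,2-dihydronaphthalen-2-yl]pent-3-enoic acid | OC(=O)C/C=C\C[C@]1(C)C=Cc2cc(CC)ccc2C1(C)C | intermediate
17 | (3Z)-5-[(2R)-6-ethyl-1,1,2-trimethyl-1,2-dihydronaphthalen-2-yl]pent-3-enoyl chloride | ClC(=O)C/C=C\C[C@]1(C)C=Cc2cc(CC)ccc2C1(C)C | intermediate (not isolated)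
18 | (3Z)-5-[(2R)-6-ethyl-1,1,2-trimethyl-1,2-dihydronaphthalen-2-yl]penta-1,3-dien-1-one (vinylketene) | O=C=C/C=C\C[C@]1(C)C=Cc2cc(CC)ccc2C1(C)C | intermediate (not isolated)
19 | bridged vinylcyclobutanone (7S,8R,11R,12R) | CCc1ccc2c(c1)[C@H]1[C@@H]3C(=O)[C@H]1[C@@](C)(CC=C3)C2(C)C | intermediate
20 | allylic γ-lactone (7S,8R,11R,12R), alkene C14=C15 | CCc1ccc2c(c1)[C@H]1[C@@H]3OC(=O)[C@H]1[C@@](C)(CC=C3)C2(C)C | intermediate
21 | 15-hydroperoxy lactone, alkene C13=C14 (C15 configuration open) | CCc1ccc2c(c1)[C@H]1[C@@H]3OC(=O)[C@H]1[C@@](C)(C=CC3OO)C2(C)C | intermediate (not isolated)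
22 | didebromosalimabromide (7S,8S,11R,12R) | CCc1ccc2c(c1)[C@H]1[C@@H]3OC(=O)[C@H]1[C@@](C)(C=CC3=O)C2(C)C | intermediate
23 | salimabromide | CCc1c(Br)cc2c(c1Br)[C@H]1[C@@H]3OC(=O)[C@H]1[C@@](C)(C=CC3=O)C2(C)C | target

**Step count and risks**

Total step count: 11. Longest linear sequence: 11 (steps 1–11).

Steps most likely to fail:

1. Step 8 (ketene cycloaddition). The vinylketene may be drained by dimerisation, or by a [1,5]-hydrogen shift from C13 to C10, before it adds to the hindered C7=C11 bond. The fallback sets out from 16 and comes back at 19. Acid 16 would be coupled with pyrrolidine (EDC·HCl, CH2Cl2) to (3Z)-5-[(2R)-6-ethyl-1,1,2-trimethyl-1,2-dihydronaphthalen-2-yl]-1-(pyrrolidin-1-yl)pent-3-en-1-one F1. Tf2O and 2,4,6-trimethylpyridine in 1,2-dichloroethane (0 → 80 °C) would convert it into the vinylketeniminium triflate F2, a cationic and much more electrophilic partner that should add stepwise to the styrene bond with the same regiochemistry to give the cyclobutaniminium triflate F3. Aqueous NaHCO3 would hydrolyse it to cyclobutanone 19.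

2. Step 9 (Baeyer–Villiger oxidation). Migration may be poorly regioselective, with C11 competing with C8, so that the isomeric lactone with oxygen on C11 forms. The fallback sets out from 19 and comes back at 22; it makes the C8–O9 bond by oxidative lactonisation instead of oxygen insertion. Photo-oxygenation and dehydration of 19 under the conditions of step 10 would give, through the 15-hydroperoxy cyclobutanone F4, the non-enolisable cyclobutanone–enone diketone F5. LiOH in THF/H2O at 0 °C should open the strained ring by retro-Claisen cleavage of C8–C10 only, because C8 leaves as the enolate of the C15 enone, to give the keto acid F6 (carboxylic acid C10 on C11, C8 a methylene group). PhI(OH)OTs in MeCN at 60 °C would then oxidise C8, the only enolisable α-position of the ketone, with capture by the cis carboxylate (keto-γ-lactonisation of a 5-oxo acid), which gives 22.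

3. Step 10 (singlet-oxygen ene reaction). The cis-disubstituted alkene, deactivated by the allylic acyloxy group, may react too slowly, with bleaching of the sensitiser and decomposition of the hydroperoxide. The fallback sets out from 20 and comes back at 22. Epoxidation with dimethyldioxirane in acetone would give the 14,15-epoxy lactone F7. PhSeNa (from (PhSe)2 and NaBH4, EtOH) should open it at C14, the carbon remote from the acyloxy-bearing C8, to the 14-phenylselanyl-15-hydroxy lactone F8. Oxidation with H2O2/pyridine and selenoxide syn-elimination away from the carbinol carbon would give the 15-hydroxy allylic alcohol F9 (alkene C13=C14). Dess–Martin periodinane would oxidise it to 22.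

**Further compounds**

F1 | step 8 | (3Z)-5-[(2R)-6-ethyl-1,1,2-trimethyl-1,2-dihydronaphthalen-2-yl]-1-(pyrrolidin-1-yl)pent-3-en-1-one | O=C(C/C=C\C[C@]1(C)C=Cc2cc(CC)ccc2C1(C)C)N1CCCC1
F2 | step 8 | 1-{(3Z)-5-[(2R)-6-ethyl-1,1,2-trimethyl-1,2-dihydronaphthalen-2-yl]penta-1,3-dien-1-ylidene}pyrrolidin-1-ium trifluoromethanesulfonate (vinylketeniminium triflate) | C(=C=[N+]1CCCC1)/C=C\C[C@]1(C)C=Cc2cc(CC)ccc2C1(C)C.[O-]S(=O)(=O)C(F)(F)F
F3 | step 8 | cyclobutaniminium triflate corresponding to 19 (C10=N+ pyrrolidinium, ring configuration as in 19) | CCc1ccc2c(c1)[C@H]1[C@@H]3C(=[N+]4CCCC4)[C@H]1[C@@](C)(CC=C3)C2(C)C.[O-]S(=O)(=O)C(F)(F)F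
F4 | step 9 | 15-hydroperoxy cyclobutanone, alkene C13=C14 (ring configuration as in 19, C15 open) | CCc1ccc2c(c1)[C@H]1[C@@H]3C(=O)[C@H]1[C@@](C)(C=CC3OO)C2(C)C
F5 | step 9 | cyclobutanone–enone diketone (C10 and C15 ketones, alkene C13=C14, ring configuration as in 19) | CCc1ccc2c(c1)[C@H]1[C@@H]3C(=O)[C@H]1[C@@](C)(C=CC3=O)C2(C)C
F6 | step 9 | keto acid (carboxylic acid C10 on C11, C8 methylene, C15 ketone, alkene C13=C14; C7, C11, C12 as in 19) | CCc1ccc2c(c1)[C@H]1CC(=O)C=C[C@](C)([C@@H]1C(=O)O)C2(C)C
F7 | step 10 | 14,15-epoxy lactone (ring configuration as in 20, epoxide face open) | CCc1ccc2c(c1)[C@H]1[C@@H]3OC(=O)[C@H]1[C@@](C)(CC4OC43)C2(C)C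
F8 | step 10 | 14-phenylselanyl-15-hydroxy lactone (ring configuration as in 20) | CCc1ccc2c(c1)[C@H]1[C@@H]3OC(=O)[C@H]1[C@@](C)(CC([Se]c4ccccc4)C3O)C2(C)C
F9 | step 10 | 15-hydroxy lactone, alkene C13=C14 (ring configuration as in 22, C15 open) | CCc1ccc2c(c1)[C@H]1[C@@H]3OC(=O)[C@H]1[C@@](C)(C=CC3O)C2(C)C
A1 | direct plan | (3aS)-7-ethyl-3a,4,4-trimethyl-3a,4-dihydronaphtho[2,3-c]furan-1(3H)-one | O=C1OC[C@]2(C)C1=Cc1cc(CC)ccc1C2(C)C
A2 | direct plan | (3aR,9S,9aR)-7-ethyl-3a,4,4-trimethyl-9-(nitromethyl)-3a,4,9,9a-tetrahydronaphtho[2,3-c]furan-1(3H)-one | CCc1ccc2c(c1)[C@@H](C[N+](=O)[O-])[C@H]1C(=O)OC[C@@]1(C)C2(C)C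
A3 | direct plan | (3aR,4R,9bS)-1-acetyl-7,9-dibromo-8-ethyl-4,5,5-trimethyl-3-oxo-1,3,3a,4,5,9b-hexahydronaphtho[1,2-c]furan-4-carbaldehyde (C1 epimers) | CCc1c(Br)cc2c(c1Br)[C@H]1C(C(C)=O)OC(=O)[C@H]1[C@@](C)(C=O)C2(C)C
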